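## Analysis of the target

The target (32) is carnosol with an acetoxy group on C16. It is an abieta-8,11,13-triene whose C20 carboxyl on C10 is lactonised onto the benzylic C7 oxygen. Ring B and the lactone therefore form a 2-oxabicyclo[2.2.2]octene, fused to ring A (4,4-dimethylcyclohexane) on one side and to the catechol ring C on the other. Three of the four stereocentres, C5 (S), C7 (S) and C10 (R), sit in this rigid cage and depend on each other: the lactone must bridge ring B on one face, and H5 lies anti to C20 (trans A/B relationship). The fourth, C15 (S), is a benzylic CH that exists only because one methyl of the carnosol isopropyl group is oxygenated; it is remote from the cage, and the core cannot be expected to control it. The sensitive groups are the catechol (air oxidation to the ortho-quinone), the primary acetate (which cannot be installed selectively once two phenols are free), the benzylic C7–O lactone bond and the benzylic C15–H. The difficulties are the remote C15 centre, the order in which acetate and phenols appear, and the quaternary C10 next to the C11 oxygen. The strategy rests on one feature: removing C11–C14 of ring C leaves the cage with a plain C8=C9 alkene, and C11(O)–C12–C13(side chain)–C14 maps onto a 3-substituted cyclobutenone that can carry C15 and its acetate from the chiral pool.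

## Retrosynthetic reasoning

**C12–O (32 to 30).** The catechol is unmasked last because it is the most oxidation-prone function. Phenol 30 has only one free ortho position (C12; the other ortho carbon, C9, is substituted), so a phenol-directed ortho-oxygenation with a pentavalent iodine reagent followed by reduction can only give the 11,12-pattern. No phenol protecting group is needed and the acetate is already in place.

**C8–C14 and C9–C11 (30 to 18 + 26).** Ring C is cut at the two bonds that join it to the cage. This gives alkenylstannane 18 (tin on C8, hydrogen on C9) and 4-chlorocyclobutenone 26. In the forward direction a palladium coupling joins C8 to the CHCl carbon, the four-membered ring opens to a dienylketene, and a 6π closure onto C9 gives the phenol. The cut is made here because it delivers the arene, the C11 oxygen and the complete side chain with C15 in one step, and regiochemistry follows from connectivity alone. Building the arene first would force the chiral side chain through many aromatic substitution steps.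

**Four-membered ring (26 to 25 to 24, then 22, 21, 20, 19).** The cyclobutenone is disconnected at C11–C12 and C13–C14, a ketene plus alkyne [2+2]. A dihaloketene adds to terminal alkyne 24 with the carbonyl carbon on the terminal CH, which places the side chain on the future C13. One chlorine is then removed to give 26. Alkyne 24 comes from hydroxy ester 19 by silylation, reduction to aldehyde 21, one-carbon homologation to 22 and exchange of silyl for acetyl. The CH2OH of 19 becomes C16 and the ester carbon becomes C13, which gives 15S without any stereoselective step.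

**C8–Sn and the C3 oxygen (18 to 17 to 13 to 11).** The tin comes from the alkenyl bromide 17 by palladium-catalysed exchange with a distannane. Bromide 17 is traced to ketone 13 and silyl ether 11, in which C3 carries a temporary oxygen. That oxygen is the only source of absolute configuration for the cage. It is removed by an ionic sequence (ketone, tosylhydrazone, hydride) because a radical deoxygenation would also attack the C8–Br bond.

**C5–C10 and C6–C7 (11 to 10).** The cage is opened by a retro-[4+2] reaction to the 3-alkyl-5-bromo-2-pyrone 10. In the forward direction the pyrone adds across its C3 and C6 positions to the tethered terminal alkene, which forms ring A, the lactone bridge and all three cage stereocentres at once. The bromine activates the diene and becomes the C8 handle. The natural C5 configuration needs the exo mode (C4 under the lactone half of the pyrone), and the absolute sense needs the C3 silyl ether in the equatorial site of the chair-like tether. The equatorial preference is small next to the gem-dimethyl group and the exo/endo preference is not predictable with confidence. All four possible adducts are diastereomers, however, so isolating 11 secures both relative and absolute configuration.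

**C1–C10 (10 to 2 + 8, through 9).** The tether is attached by an sp2–sp3 cross-coupling at the bromide next to the pyrone carbonyl of 2, which is the site zerovalent palladium prefers. The nucleophile is alkylzinc 9, made from iodide 8; its oxygen is γ to zinc, so it cannot eliminate. A hydroboration-based partner was avoided because the tether would then carry two monosubstituted vinyl groups, and a borane has no reliable way to choose between them.

**C3–C4 (8 to 7, 6, 5, then 3 + 4).** The carbinol next to the quaternary carbon is made by reverse prenylation of aldehyde 3 with the prenyl metal 4 under reagent control. This forms C3–C4, the gem-dimethyl carbon and the vinyl group in one step. Protecting-group changes then convert the primary oxygen into iodide.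

**Pyrone (2 to 1).** The dibromide is made in one step from coumalic acid 1 by bromination and bromodecarboxylation.

## Alternatives that were turned down

**Alternative 1:** The same two cage bonds (C5–C10, C6–C7) are cut, but with ring C already present. Arylacetic acid A2, which carries an ortho formyl group, is dehydrated in the flask to the ortho-quinoid pyranone A3. A3 adds across C10 and C7 to the tethered vinyl group and gives A1, the 3β-silyloxy carnosol lactone as its catechol dimethyl ether.
- For: the diene regains aromaticity, so this cycloaddition should run faster and at lower temperature than the pyrone addition in step 7 of the chosen route. The C11/C12 oxygens and C15 are in place from the start. On these two points it is the stronger plan.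
- Against: A2 is a pentasubstituted benzene with five different groups that must be assembled regioselectively while the chiral side chain is carried along. The facial control rests on the same weak C3 silyl ether and the same open exo/endo question. After the key step, C3 must be deoxygenated and two aryl methyl ethers cleaved in the presence of a primary acetate and a benzylic lactone, both of which are at risk under the Lewis-acidic conditions this needs.
- Comparison: the chosen route has the less certain ring-forming step, but it delivers the arene as a free phenol with the side chain attached and needs one operation afterwards.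

**Alternative 2:** Ring A is cut at C1–C10 and C4–C5. The enolic β-keto ester A5 adds through C10 to methyl vinyl ketone A6 under a bifunctional cinchona thiourea, and amine-mediated cyclodehydration gives the tricyclic enone A4.
- For: the C10 quaternary centre is set by catalysis with no temporary stereocentre, using robust and scalable reactions. On enantiocontrol this is the stronger plan.
- Against: A4 still lacks both C4 methyl groups, the C5 stereocentre and the C7 oxygen, and it carries a C3 ketone. It would need deconjugative dimethylation, C3 deoxygenation, trans-selective reduction of the resulting alkene next to the hindered ester, benzylic oxidation, lactonisation, ether cleavage and silyl-to-acetyl exchange, at least eight further steps. The Michael addition also takes place at a carbon flanked by the peri methoxy group.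
- Comparison: the chosen route sets C5, C7 and C10 in one cycloaddition and needs one operation after the key step, at the cost of a temporary C3 oxygen.

**Alternative 3:** Only the C16–O bond is cut. Carnosol A8 is converted into its bis(diethylsilyl) ether A9, and an iridium catalyst with a chiral ligand and a hydrogen acceptor silylates one methyl group of the isopropyl unit. This gives the benzoxasiline A7 and creates C15.
- For: it is by far the shortest plan, and the skeleton and three stereocentres come from the natural product. On step economy it clearly wins.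
- Against: the catalyst must distinguish two diastereotopic methyl groups on a chiral, crowded substrate through a six-membered silacycle, with a second Si–H group nearby. Oxidation of the C–Si bond with peroxide in the presence of a catechol, and acetylation of the primary alcohol beside two phenols, are both delicate. The route depends on a supply of the natural product.
- Comparison: the chosen route is a de novo synthesis in which C15 comes from the chiral pool with certainty, the acetate is installed before any phenol exists, and the two fragments can be varied independently.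

Key step: step 18

Remark: carbons are numbered as in abietane throughout (C20 is the lactone carbonyl carbon on C10), also in intermediates that lack ring C; 3, 4 (as a solution) and 19 are taken as commercial.

## Route

Step 1
Reactants: 1 coumalic acid
Product: 2 3,5-dibromo-2H-pyran-2-one
Conditions: NBS, LiOAc, MeCN–H2O, rt
Reagents that add atoms: N-bromosuccinimide, O=C1CCC(=O)N1Br
Why: Electrophilic bromination at C3 and bromodecarboxylation at C5 of a 2-pyrone carboxylic acid give the dibromide in one operation; no stereocentre is involved.

Step 2
Reactants: 3 3-[(tert-butyldimethylsilyl)oxy]propanal; 4 prenylmagnesium chloride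
Product: 5 (3S)-1-[(tert-butyldimethylsilyl)oxy]-4,4-dimethylhex-5-en-3-ol
Conditions: (+)-Ipc2BOMe [from (−)-α-pinene], 4, Et2O, −78 → 0 °C; then 3, −78 °C; then NaOH, H2O2, 0 °C → rt
Reagents that add atoms: none
Why: Brown reverse prenylation: the B-prenyl borane formed from 4 adds through its γ-carbon in a chair six-membered transition state, which builds the quaternary C4 with its vinyl group. The isopinocampheyl groups derived from (−)-α-pinene direct attack to the Re face of 3, which sets C3 as S.

Step 3
Reactants: 5 (3S)-1-[(tert-butyldimethylsilyl)oxy]-4,4-dimethylhex-5-en-3-ol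
Product: 6 (3S)-1,3-bis[(tert-butyldimethylsilyl)oxy]-4,4-dimethylhex-5-ene
Conditions: TBSOTf, 2,6-lutidine, CH2Cl2, −78 → 0 °C
Reagents that add atoms: tert-butyldimethylsilyl triflate, CC(C)(C)[Si](C)(C)OS(=O)(=O)C(F)(F)F
Why: Silyl triflate silylation of a hindered secondary alcohol next to a quaternary carbon; C3 is not touched.

Step 4
Reactants: 6 (3S)-1,3-bis[(tert-butyldimethylsilyl)oxy]-4,4-dimethylhex-5-ene
Product: 7 (3S)-3-[(tert-butyldimethylsilyl)oxy]-4,4-dimethylhex-5-en-1-ol
Conditions: camphorsulfonic acid (cat.), MeOH–CH2Cl2, 0 °C
Reagents that add atoms: none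
Why: Acid-catalysed methanolysis removes the unhindered primary silyl ether much faster than the secondary one flanked by the quaternary carbon.

Step 5
Reactants: 7 (3S)-3-[(tert-butyldimethylsilyl)oxy]-4,4-dimethylhex-5-en-1-ol
Product: 8 tert-butyl{[(3S)-1-iodo-4,4-dimethylhex-5-en-3-yl]oxy}dimethylsilane
Conditions: I2, PPh3, imidazole, CH2Cl2, 0 °C → rt
Reagents that add atoms: iodine, II
Why: Appel-type iodination of a primary alcohol by SN2 displacement of the oxyphosphonium group; the stereocentre is two carbons away and not involved.

Step 6
Reactants: 8 tert-butyl{[(3S)-1-iodo-4,4-dimethylhex-5-en-3-yl]oxy}dimethylsilane; 2 3,5-dibromo-2H-pyran-2-one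
Product: 10 5-bromo-3-[(3S)-3-(tert-butyldimethylsilyloxy)-4,4-dimethylhex-5-en-1-yl]-2H-pyran-2-one, via alkylzinc iodide 9 (not isolated)
Conditions: Zn dust (BrCH2CH2Br, Me3SiCl activation), LiCl, THF, 25–40 °C; then 2 (1.2 equiv), Pd(PPh3)4 (5 mol %), THF, 25–45 °C
Reagents that add atoms: none
Why: Zinc inserts into the primary C–I bond to give an alkylzinc that tolerates the γ-silyl ether, the alkene and the pyrone lactone. The Negishi coupling then occurs at the C3 bromide next to the carbonyl of 2, the site preferred by zerovalent palladium in a weakly polar medium without copper salts, and leaves the C5 bromide.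

Step 7
Reactants: 10 5-bromo-3-[(3S)-3-(tert-butyldimethylsilyloxy)-4,4-dimethylhex-5-en-1-yl]-2H-pyran-2-one
Product: 11 (1R,4S,6S,8S)-9-bromo-4-(tert-butyldimethylsilyloxy)-5,5-dimethyl-12-oxatricyclo[6.2.2.0^1,6]dodec-9-en-11-one
Conditions: PhMe (0.01 M), BHT (cat.), sealed tube, 110 °C
Reagents that add atoms: none
Why: Intramolecular pyrone Diels–Alder reaction of a 3-tethered 5-bromo-2-pyrone with a terminal alkene forms C5–C10 and C6–C7 and closes ring A through a chair-like four-carbon tether. The exo mode (C4 under the lactone half of the pyrone) gives H5 anti to C20, and the C3 silyl ether in the equatorial site selects the face that leads to 5S,7S,10R. Both preferences are expected to be modest, so 11 is separated here from its diastereomers; C3 is fixed, so none of them is its enantiomer.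

Step 8
Reactants: 11 (1R,4S,6S,8S)-9-bromo-4-(tert-butyldimethylsilyloxy)-5,5-dimethyl-12-oxatricyclo[6.2.2.0^1,6]dodec-9-en-11-one
Product: 13 (1R,6S,8S)-9-bromo-5,5-dimethyl-12-oxatricyclo[6.2.2.0^1,6]dodec-9-ene-4,11-dione, via secondary alcohol 12 (not isolated)
Conditions: CrO3, H2SO4, H2O (Jones reagent), acetone, 0 °C → rt
Reagents that add atoms: none
Why: Jones oxidation: the aqueous acid cleaves the silyl ether and CrO3 oxidises the freed secondary alcohol in the same flask. The lactone and the alkenyl bromide are inert, and the temporary C3 stereocentre is erased after it has done its work.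

Step 9
Reactants: 13 (1R,6S,8S)-9-bromo-5,5-dimethyl-12-oxatricyclo[6.2.2.0^1,6]dodec-9-ene-4,11-dione
Product: 14 (1R,6S,8S)-9-bromo-5,5-dimethyl-12-oxatricyclo[6.2.2.0^1,6]dodec-9-ene-4,11-dione 4-(4-methylbenzenesulfonyl)hydrazone
Conditions: TsNHNH2, pyridinium tosylate (cat.), EtOH, 60 °C
Reagents that add atoms: 4-methylbenzenesulfonyl hydrazide, Cc1ccc(cc1)S(=O)(=O)NN
Why: Condensation of the ketone with tosylhydrazide; the carbonyl is hindered on one side only (C2 is a methylene) and the weakly nucleophilic hydrazide leaves the lactone alone. The hydrazone is a likely point for crystallisation.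

Step 10
Reactants: 14 (1R,6S,8S)-9-bromo-5,5-dimethyl-12-oxatricyclo[6.2.2.0^1,6]dodec-9-ene-4,11-dione 4-(4-methylbenzenesulfonyl)hydrazone
Product: 17 (1R,6S,8S)-9-bromo-5,5-dimethyl-12-oxatricyclo[6.2.2.0^1,6]dodec-9-en-11-one, via N-boryl tosylhydrazide 15 (not isolated), via alkyldiazene 16 (not isolated)
Conditions: catecholborane, CHCl3, 0 °C → rt; then NaOAc·3H2O, reflux
Reagents that add atoms: none
Why: Kabalka deoxygenation: boron delivers hydride to the C=N carbon, acetate then induces loss of sulfinate, and the diazene expels N2 to leave a CH2 group. The conditions are neither radical nor strongly basic, so the C8–Br bond, the C8=C9 alkene and the lactone survive.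

Step 11
Reactants: 17 (1R,6S,8S)-9-bromo-5,5-dimethyl-12-oxatricyclo[6.2.2.0^1,6]dodec-9-en-11-one
Product: 18 (1R,6S,8S)-5,5-dimethyl-9-(trimethylstannyl)-12-oxatricyclo[6.2.2.0^1,6]dodec-9-en-11-one
Conditions: Me3SnSnMe3, Pd(PPh3)4 (5 mol %), PhMe, 90 °C
Reagents that add atoms: hexamethyldistannane, C[Sn](C)(C)[Sn](C)(C)C
Why: Palladium-catalysed stannylation of an alkenyl bromide with a distannane (oxidative addition, tin–tin transmetalation, reductive elimination). No stereocentre is touched and the temperature is well below that of CO2 extrusion.

Step 12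
Reactants: 19 methyl (R)-3-hydroxy-2-methylpropanoate
Product: 20 methyl (R)-3-[(tert-butyldimethylsilyl)oxy]-2-methylpropanoate
Conditions: TBSCl, imidazole, CH2Cl2, 0 °C → rt
Reagents that add atoms: tert-butyldimethylsilyl chloride, CC(C)(C)[Si](C)(C)Cl
Why: Standard silylation of a primary alcohol; the α-stereocentre is not affected under these mild conditions.

Step 13
Reactants: 20 methyl (R)-3-[(tert-butyldimethylsilyl)oxy]-2-methylpropanoate
Product: 21 (R)-3-[(tert-butyldimethylsilyl)oxy]-2-methylpropanal
Conditions: i-Bu2AlH, CH2Cl2, −78 °C; potassium sodium tartrate work-up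
Reagents that add atoms: none
Why: Partial reduction of the ester stops at the tetrahedral aluminium hemiacetal at −78 °C and gives the aldehyde on work-up; the cold, buffered work-up keeps the α-stereocentre intact.

Step 14
Reactants: 21 (R)-3-[(tert-butyldimethylsilyl)oxy]-2-methylpropanal
Product: 22 (S)-tert-butyldimethyl[(2-methylbut-3-yn-1-yl)oxy]silane
Conditions: MeC(O)C(N2)P(O)(OMe)2, K2CO3, MeOH, 0 °C → rt
Reagents that add atoms: dimethyl (1-diazo-2-oxopropyl)phosphonate, CC(=O)C(=[N+]=[N-])P(=O)(OC)OC
Why: Seyferth–Gilbert homologation in the Ohira–Bestmann form (addition of the diazophosphonate anion, cycloelimination, 1,2-hydrogen shift of the alkylidene carbene). The mild base at 0 °C keeps enolisation of the aldehyde slower than addition, so the stereocentre is carried over; it is now S only because the CIP priorities change.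

Step 15
Reactants: 22 (S)-tert-butyldimethyl[(2-methylbut-3-yn-1-yl)oxy]silane
Product: 24 (S)-2-methylbut-3-yn-1-yl acetate, via alkynol 23 (not isolated)
Conditions: Bu4NF, THF, 0 °C → rt; then Ac2O, Et3N, DMAP (cat.), 0 °C → rt
Reagents that add atoms: acetic anhydride, CC(=O)OC(C)=O
Why: Fluoride desilylation followed by acylation in the same flask, so that the volatile alcohol 23 is never concentrated. The acetate is installed here because it could not be introduced selectively once phenols are present.

Step 16
Reactants: 24 (S)-2-methylbut-3-yn-1-yl acetate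
Product: 25 (S)-2-(4,4-dichloro-3-oxocyclobut-1-en-1-yl)propyl acetate
Conditions: Cl3CCOCl, Zn(Cu), Et2O–DME, rt
Reagents that add atoms: trichloroacetyl chloride, ClC(Cl)(Cl)C(Cl)=O
Why: [2+2] cycloaddition of dichloroketene, made in the flask, with a terminal alkyne; the ketene carbonyl carbon bonds to the terminal CH, so the side chain ends up on the ring carbon next to CCl2. The neutral conditions leave the propargylic stereocentre alone.

Step 17
Reactants: 25 (S)-2-(4,4-dichloro-3-oxocyclobut-1-en-1-yl)propyl acetate
Product: 26 (2S)-2-(4-chloro-3-oxocyclobut-1-en-1-yl)propyl acetate (mixture at the CHCl carbon)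
Conditions: Zn dust (1.1 equiv), AcOH, TMEDA, EtOH, 0 °C
Reagents that add atoms: none
Why: Zinc reduction of an α,α-dichloro ketone through the zinc enolate, stopped after one C–Cl bond by limiting the metal and the temperature. Protonation at the α-carbon gives the 4-chloro isomer as a mixture at CHCl, which does not matter because that carbon becomes aromatic.

Step 18
Reactants: 18 (1R,6S,8S)-5,5-dimethyl-9-(trimethylstannyl)-12-oxatricyclo[6.2.2.0^1,6]dodec-9-en-11-one; 26 (2S)-2-(4-chloro-3-oxocyclobut-1-en-1-yl)propyl acetate
Product: 30 (5S,7S,10R,15S)-16-acetoxy-11-hydroxyabieta-8,11,13-trien-20,7-olide, via alkenylcyclobutenone 27 (not isolated), via dienylketene 28 (not isolated), via cyclohexadienone 29 (not isolated)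
Conditions: Pd2(dba)3 (5 mol %), P(2-furyl)3 (20 mol %), dioxane, 50 °C, then 100 °C
Reagents that add atoms: none
Why: Zerovalent palladium inserts into the allylic C–Cl bond of 26 to give an oxocyclobutenyl palladium chloride, the alkenyl group is transferred from tin (the weakly donating furylphosphine speeds this slow step), and reductive elimination joins C8 to the ring carbon that becomes C14, giving 27; bond formation at either end of the allyl unit leads to the same constitution. On warming, 27 opens by a conrotatory 4π electrocyclic cleavage of the bond between the carbonyl carbon and the CH carbon to give dienylketene 28; the opening is reversible, so material is funnelled through the isomer in which the ketene and C8 are cis. Ring C then closes by a thermal disrotatory 6π electrocyclisation of the C11=C12–C13=C14–C8=C9 triene, which forms C9–C11 and gives dienone 29, and a proton shift from C9 to oxygen aromatises it to 30. The closest known reaction type is the palladium-catalysed coupling of 4-chlorocyclobutenones with alkenylstannanes that runs on to phenols in the same flask; here the stannane is a bridged, α-branched cycloalkenyl one. No lasting stereocentre is created (the CHCl carbon and C9 both become aromatic), and C5, C7, C10 and C15 are spectators; C15–H is only vinylogously acidic and the medium is neutral. The selectivities needed are insertion into C–Cl in preference to ionisation of the allylic C7–O carboxylate, which the far more reactive allylic chloride and a non-polar medium should secure, and regiochemistry, which is fixed by connectivity (tin on C8, hydrogen on C9). The bath is kept at or below 100 °C so that 18 does not lose CO2 before it has coupled; once ring C is aromatic that cycloreversion is no longer available.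

Step 19
Reactants: 30 (5S,7S,10R,15S)-16-acetoxy-11-hydroxyabieta-8,11,13-trien-20,7-olide
Product: 32 (5S,7S,10R,15S)-16-acetoxy-11,12-dihydroxyabieta-8,11,13-trien-20,7-olide (16-acetoxycarnosol), via ortho-quinone 31 (not isolated)
Conditions: IBX, DMF, rt; then aq. Na2S2O4
Reagents that add atoms: 2-iodoxybenzoic acid, OI1(=O)OC(=O)c2ccccc12
Why: Phenol-directed ortho-oxygenation: the phenol binds to pentavalent iodine and oxygen is delivered within the complex to the only free ortho carbon, C12, giving the ortho-quinone. Dithionite reduces it at once to the catechol, so the quinone is never handled and the acetate and lactone see only neutral conditions.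

## Compound list

1 | coumalic acid (2-oxo-2H-pyran-5-carboxylic acid) | O=C1C=CC(C(O)=O)=CO1 | starting material
2 | 3,5-dibromo-2H-pyran-2-one | O=C1OC=C(Br)C=C1Br | intermediate
3 | 3-[(tert-butyldimethylsilyl)oxy]propanal | CC(C)(C)[Si](C)(C)OCCC=O | starting material
4 | prenylmagnesium chloride (3-methylbut-2-en-1-ylmagnesium chloride) | CC(C)=CC[Mg]Cl | starting material
5 | (3S)-1-[(tert-butyldimethylsilyl)oxy]-4,4-dimethylhex-5-en-3-ol | CC(C)(C)[Si](C)(C)OCC[C@H](O)C(C)(C)C=C | intermediate
6 | (3S)-1,3-bis[(tert-butyldimethylsilyl)oxy]-4,4-dimethylhex-5-ene | CC(C)(C)[Si](C)(C)OCC[C@H](O[Si](C)(C)C(C)(C)C)C(C)(C)C=C | intermediate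
7 | (3S)-3-[(tert-butyldimethylsilyl)oxy]-4,4-dimethylhex-5-en-1-ol | OCC[C@H](O[Si](C)(C)C(C)(C)C)C(C)(C)C=C | intermediate
8 | tert-butyl{[(3S)-1-iodo-4,4-dimethylhex-5-en-3-yl]oxy}dimethylsilane | ICC[C@H](O[Si](C)(C)C(C)(C)C)C(C)(C)C=C | intermediate
9 | [(3S)-3-(tert-butyldimethylsilyloxy)-4,4-dimethylhex-5-en-1-yl]zinc iodide | I[Zn]CC[C@H](O[Si](C)(C)C(C)(C)C)C(C)(C)C=C | intermediate
10 | 5-bromo-3-[(3S)-3-(tert-butyldimethylsilyloxy)-4,4-dimethylhex-5-en-1-yl]-2H-pyran-2-one | O=C1OC=C(Br)C=C1CC[C@H](O[Si](C)(C)C(C)(C)C)C(C)(C)C=C | intermediate
11 | (1R,4S,6S,8S)-9-bromo-4-(tert-butyldimethylsilyloxy)-5,5-dimethyl-12-oxatricyclo[6.2.2.0^1,6]dodec-9-en-11-one (abietane numbering: 5S,7S,10R; 3β-silyloxy; C8–Br) | BrC1=C[C@@]23CC[C@H](O[Si](C)(C)C(C)(C)C)C(C)(C)[C@@H]2C[C@@H]1OC3=O | intermediate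
12 | (1R,4S,6S,8S)-9-bromo-4-hydroxy-5,5-dimethyl-12-oxatricyclo[6.2.2.0^1,6]dodec-9-en-11-one | BrC1=C[C@@]23CC[C@H](O)C(C)(C)[C@@H]2C[C@@H]1OC3=O | intermediate
13 | (1R,6S,8S)-9-bromo-5,5-dimethyl-12-oxatricyclo[6.2.2.0^1,6]dodec-9-ene-4,11-dione | BrC1=C[C@@]23CCC(=O)C(C)(C)[C@@H]2C[C@@H]1OC3=O | intermediate
14 | 4-tosylhydrazone of 13 (C=N geometry immaterial) | BrC1=C[C@@]23CCC(=NNS(=O)(=O)c4ccc(C)cc4)C(C)(C)[C@@H]2C[C@@H]1OC3=O | intermediate
15 | N-(catecholboryl)-N′-tosylhydrazine on C3 of the cage of 17 (C3 configuration undefined) | BrC1=C[C@@]23CCC(N(NS(=O)(=O)c4ccc(C)cc4)B4Oc5ccccc5O4)C(C)(C)[C@@H]2C[C@@H]1OC3=O | intermediate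
16 | C3 diazene (N=NH) of the cage of 17 (C3 configuration undefined) | BrC1=C[C@@]23CCC(N=N)C(C)(C)[C@@H]2C[C@@H]1OC3=O | intermediate
17 | (1R,6S,8S)-9-bromo-5,5-dimethyl-12-oxatricyclo[6.2.2.0^1,6]dodec-9-en-11-one | BrC1=C[C@@]23CCCC(C)(C)[C@@H]2C[C@@H]1OC3=O | intermediate
18 | (1R,6S,8S)-5,5-dimethyl-9-(trimethylstannyl)-12-oxatricyclo[6.2.2.0^1,6]dodec-9-en-11-one | C[Sn](C)(C)C1=C[C@@]23CCCC(C)(C)[C@@H]2C[C@@H]1OC3=O | intermediate
19 | methyl (R)-3-hydroxy-2-methylpropanoate | OC[C@@H](C)C(=O)OC | starting material
20 | methyl (R)-3-[(tert-butyldimethylsilyl)oxy]-2-methylpropanoate | CC(C)(C)[Si](C)(C)OC[C@@H](C)C(=O)OC | intermediate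
21 | (R)-3-[(tert-butyldimethylsilyl)oxy]-2-methylpropanal | CC(C)(C)[Si](C)(C)OC[C@@H](C)C=O | intermediate
22 | (S)-tert-butyldimethyl[(2-methylbut-3-yn-1-yl)oxy]silane | CC(C)(C)[Si](C)(C)OC[C@@H](C)C#C | intermediate
23 | (S)-2-methylbut-3-yn-1-ol | OC[C@@H](C)C#C | intermediate
24 | (S)-2-methylbut-3-yn-1-yl acetate | CC(=O)OC[C@@H](C)C#C | intermediate
25 | (S)-2-(4,4-dichloro-3-oxocyclobut-1-en-1-yl)propyl acetate | CC(=O)OC[C@@H](C)C1=CC(=O)C1(Cl)Cl | intermediate
26 | (2S)-2-(4-chloro-3-oxocyclobut-1-en-1-yl)propyl acetate, mixture at the CHCl carbon | CC(=O)OC[C@@H](C)C1=CC(=O)C1Cl | intermediate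
27 | 4-alkenylcyclobutenone: 26 with Cl replaced by C8 of the cage of 18 (cage as in 18, ring CH as a mixture) | CC(=O)OC[C@@H](C)C1=CC(=O)C1C1=C[C@@]23CCCC(C)(C)[C@@H]2C[C@@H]1OC3=O | intermediate
28 | (Z)-dienylketene O=C=C12H–C13(side chain)=C14H–C8=C9, C12 and C8 cis, cage as in 18 | CC(=O)OC[C@@H](C)C(\C=C=O)=C\C1=C[C@@]23CCCC(C)(C)[C@@H]2C[C@@H]1OC3=O | intermediate
29 | cyclohexa-2,4-dienone tautomer of 30 (C11 ketone, C12=C13 and C8=C14 double bonds, C9–H sp3, mixture at C9) | CC(=O)OC[C@@H](C)C1C=C2C(C(=O)C=1)[C@@]13CCCC(C)(C)[C@@H]1C[C@@H]2OC3=O | intermediate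
30 | (5S,7S,10R,15S)-16-acetoxy-11-hydroxyabieta-8,11,13-trien-20,7-olide | CC(=O)OC[C@@H](C)c1cc2c(c(O)c1)[C@@]13CCCC(C)(C)[C@@H]1C[C@@H]2OC3=O | intermediate
31 | (5S,7S,10R,15S)-16-acetoxy-11,12-dioxoabieta-8,13-dien-20,7-olide | CC(=O)OC[C@@H](C)C1=CC2=C(C(=O)C1=O)[C@@]13CCCC(C)(C)[C@@H]1C[C@@H]2OC3=O | intermediate
32 | (5S,7S,10R,15S)-16-acetoxy-11,12-dihydroxyabieta-8,11,13-trien-20,7-olide (16-acetoxycarnosol) | CC(=O)OC[C@@H](C)c1cc2c(c(O)c1O)[C@@]13CCCC(C)(C)[C@@H]1C[C@@H]2OC3=O | target

## Step count and least certain steps

Total step count: 19 (step 1; steps 2–11 to stannane 18; steps 12–17 to cyclobutenone 26; steps 18 and 19).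
Longest linear sequence: 12 steps (3 through steps 2–11, then 18 and 19).

**Step 18 (key step).** The most likely failure is slow transfer of the α-branched alkenyl group from tin to palladium, because C8 sits next to the C7 bridgehead. Protodestannylation and thermal decay of 26 could then outrun the coupling, and zerovalent palladium could ionise the allylic C7–O carboxylate of the strained lactone instead. The fallback removes the bridge before the coupling and sets out from 18. Methanolysis (NaOMe, MeOH, 0 °C) opens the lactone to the methyl ester with a free allylic C7 alcohol, stannyl hydroxy ester F1, and TESOTf with 2,6-lutidine gives its triethylsilyl ether F2. F2 is an ordinary cyclohexenylstannane with no ionisable allylic ester. Under the conditions of step 18 it couples with 26 to alkenylcyclobutenone F3, which opens to dienylketene F4, closes to cyclohexadienone F5 and tautomerises to phenol F6. TsOH·H2O in CH2Cl2 removes the silyl group to give hydroxy ester F7, whose C7 hydroxyl is cis to the C10 ester and lactonises under the same acid. The route is rejoined at 30.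

**Step 7.** The most likely problem is insufficient discrimination between the two faces and between the exo and endo modes, because the equatorial preference of a silyl ether next to a gem-dimethyl carbon is small. A mixture of up to four diastereomers would result, and prolonged heating risks CO2 extrusion. If the facial sense is opposite to the one assumed, the antipodal borane in step 2 corrects it. If the bias is simply low, the fallback drops the C3 control element and sets out from 4 and 2. Prenylmagnesium chloride 4 opens oxetane through its γ-carbon to 4,4-dimethylhex-5-en-1-ol F8, and I2, PPh3 and imidazole give 6-iodo-3,3-dimethylhex-1-ene F9. Its zinc reagent F10 couples with 2 as in step 6 to the achiral pyrone F11. Heating as in step 7 gives 17 together with its enantiomer F12, and the two are separated by chromatography on a chiral stationary phase. The route is rejoined at 17, and steps 8–10 are not needed.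

**Step 11.** The risk is that zerovalent palladium ionises the allylic lactone C7–O bond of 17 in competition with insertion into C8–Br, so that the distannane is consumed by an allyl palladium species. The fallback sets out from 17. Methanolysis as above gives bromo hydroxy ester F13 and TESOTf its silyl ether F14, which has no allylic carboxylate. Stannylation under the conditions of step 11 gives F2, and the sequence of the fallback for step 18 (F3 to F7) is then followed. The route is rejoined at 30.

**Step 19.** Oxidation may go beyond the ortho-quinone, or the quinone may tautomerise towards the benzylic C7 position before it is reduced, since the ring carries only alkyl donors beside the phenol. The fallback introduces the oxygen through carbon and sets out from 30. Ortho-formylation (MgCl2, Et3N, paraformaldehyde, MeCN, reflux) can only reach C12 and gives salicylaldehyde F15. Baeyer–Villiger oxidation with mCPBA gives aryl formate F16, and brief treatment with KHCO3 in MeOH at 0 °C cleaves the formate much faster than the primary acetate. The route is rejoined at 32.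

**Step 14.** The risk is partial loss of configuration at the α-carbon of aldehyde 21 by enolisation under carbonate in methanol, which would erode C15. The fallback avoids equilibrating base and sets out from 21. CBr4 and PPh3 (CH2Cl2, 0 °C) give dibromoalkene F17, and n-BuLi (THF, −78 °C) converts it through lithium acetylide F18 into the alkyne on aqueous quench. The route is rejoined at 22.

## Further compounds

F1 | step 18 | methyl ester of the ring-opened stannane: C10–CO2Me, C7–OH, C8–SnMe3 (centres as in 18) | C[Sn](C)(C)C1=C[C@@]2(C(=O)OC)CCCC(C)(C)[C@@H]2C[C@@H]1O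
F2 | step 18 | triethylsilyl ether of F1 | C[Sn](C)(C)C1=C[C@@]2(C(=O)OC)CCCC(C)(C)[C@@H]2C[C@@H]1O[Si](CC)(CC)CC
F3 | step 18 | 4-alkenylcyclobutenone of the ring-opened series (ring CH as a mixture) | CC(=O)OC[C@@H](C)C1=CC(=O)C1C1=C[C@@]2(C(=O)OC)CCCC(C)(C)[C@@H]2C[C@@H]1O[Si](CC)(CC)CC
F4 | step 18 | (Z)-dienylketene of the ring-opened series | CC(=O)OC[C@@H](C)C(\C=C=O)=C\C1=C[C@@]2(C(=O)OC)CCCC(C)(C)[C@@H]2C[C@@H]1O[Si](CC)(CC)CC
F5 | step 18 | cyclohexa-2,4-dienone of the ring-opened series (mixture at C9) | CC(=O)OC[C@@H](C)C1C=C2C(C(=O)C=1)[C@@]1(C(=O)OC)CCCC(C)(C)[C@@H]1C[C@@H]2O[Si](CC)(CC)CC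
F6 | step 18 | methyl (5S,7S,10R,15S)-16-acetoxy-11-hydroxy-7-(triethylsilyloxy)abieta-8,11,13-trien-20-oate | CC(=O)OC[C@@H](C)c1cc2c(c(O)c1)[C@@]1(C(=O)OC)CCCC(C)(C)[C@@H]1C[C@@H]2O[Si](CC)(CC)CC
F7 | step 18 | methyl (5S,7S,10R,15S)-16-acetoxy-7,11-dihydroxyabieta-8,11,13-trien-20-oate | CC(=O)OC[C@@H](C)c1cc2c(c(O)c1)[C@@]1(C(=O)OC)CCCC(C)(C)[C@@H]1C[C@@H]2O
F8 | step 7 | 4,4-dimethylhex-5-en-1-ol | C=CC(C)(C)CCCO
F9 | step 7 | 6-iodo-3,3-dimethylhex-1-ene | C=CC(C)(C)CCCI
F10 | step 7 | (4,4-dimethylhex-5-en-1-yl)zinc iodide | I[Zn]CCCC(C)(C)C=C
F11 | step 7 | 5-bromo-3-(4,4-dimethylhex-5-en-1-yl)-2H-pyran-2-one | O=C1OC=C(Br)C=C1CCCC(C)(C)C=C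
F12 | step 7 | (1S,6R,8R)-9-bromo-5,5-dimethyl-12-oxatricyclo[6.2.2.0^1,6]dodec-9-en-11-one (enantiomer of 17) | BrC1=C[C@]23CCCC(C)(C)[C@H]2C[C@H]1OC3=O
F13 | step 11 | methyl ester of the ring-opened bromide: C10–CO2Me, C7–OH, C8–Br (centres as in 17) | BrC1=C[C@@]2(C(=O)OC)CCCC(C)(C)[C@@H]2C[C@@H]1O
F14 | step 11 | triethylsilyl ether of F13 | BrC1=C[C@@]2(C(=O)OC)CCCC(C)(C)[C@@H]2C[C@@H]1O[Si](CC)(CC)CC
F15 | step 19 | (5S,7S,10R,15S)-16-acetoxy-12-formyl-11-hydroxyabieta-8,11,13-trien-20,7-olide | CC(=O)OC[C@@H](C)c1cc2c(c(O)c1C=O)[C@@]13CCCC(C)(C)[C@@H]1C[C@@H]2OC3=O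
F16 | step 19 | (5S,7S,10R,15S)-16-acetoxy-12-formyloxy-11-hydroxyabieta-8,11,13-trien-20,7-olide | CC(=O)OC[C@@H](C)c1cc2c(c(O)c1OC=O)[C@@]13CCCC(C)(C)[C@@H]1C[C@@H]2OC3=O
F17 | step 14 | (S)-tert-butyl[(4,4-dibromo-2-methylbut-3-en-1-yl)oxy]dimethylsilane | CC(C)(C)[Si](C)(C)OC[C@@H](C)C=C(Br)Br
F18 | step 14 | lithium acetylide of 22 | CC(C)(C)[Si](C)(C)OC[C@@H](C)C#C[Li]
A1 | alternative 1 | 3β-(tert-butyldimethylsilyloxy)-16-acetoxycarnosol 11,12-dimethyl ether | CC(=O)OC[C@@H](C)c1cc2c(c(OC)c1OC)[C@@]13CC[C@H](O[Si](C)(C)C(C)(C)C)C(C)(C)[C@@H]1C[C@@H]2OC3=O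
A2 | alternative 1 | 2-aryl-5-(tert-butyldimethylsilyloxy)-6,6-dimethyloct-7-enoic acid, aryl = 6-formyl-2,3-dimethoxy-4-[(S)-1-acetoxyprop-2-yl]phenyl (mixture at the α-carbon) | CC(=O)OC[C@@H](C)c1cc(C=O)c(C(CC[C@H](O[Si](C)(C)C(C)(C)C)C(C)(C)C=C)C(O)=O)c(OC)c1OC
A3 | alternative 1 | ortho-quinoid 2-benzopyran-3-one formed from A2 by dehydration | CC(=O)OC[C@@H](C)C1=CC2=COC(=O)C(CC[C@H](O[Si](C)(C)C(C)(C)C)C(C)(C)C=C)=C2C(OC)=C1OC
A4 | alternative 2 | tricyclic enone: C10 methyl ester, C3 ketone, C4=C5 alkene, 11,12-dimethoxy, C13 (S)-1-(tert-butyldimethylsilyloxy)prop-2-yl | COC(=O)[C@]12CCC(=O)C=C1CCc1cc([C@H](C)CO[Si](C)(C)C(C)(C)C)c(OC)c(OC)c12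
A5 | alternative 2 | methyl 7,8-dimethoxy-2-oxo-6-[(S)-1-(tert-butyldimethylsilyloxy)prop-2-yl]-1,2,3,4-tetrahydronaphthalene-1-carboxylate | COC(=O)C1C(=O)CCc2cc([C@H](C)CO[Si](C)(C)C(C)(C)C)c(OC)c(OC)c12
A6 | alternative 2 | methyl vinyl ketone | CC(=O)C=C
A7 | alternative 3 | C16-silylated benzoxasiline of carnosol with a diethylsilyl ether on the C11 oxygen | C[C@@H]1C[Si](CC)(CC)Oc2c1cc3c(c2O[SiH](CC)CC)[C@@]45CCCC(C)(C)[C@@H]4C[C@@H]3OC5=O
A8 | alternative 3 | carnosol | CC(C)c1cc2c(c(O)c1O)[C@@]13CCCC(C)(C)[C@@H]1C[C@@H]2OC3=O
A9 | alternative 3 | carnosol 11,12-bis(diethylsilyl) ether | CC(C)c1cc2c(c(O[SiH](CC)CC)c1O[SiH](CC)CC)[C@@]13CCCC(C)(C)[C@@H]1C[C@@H]2OC3=O
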